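## Retrosynthetic overview

1. Feature: the only carbocycle of 16 has a C1 ketone, a C2=C3 methoxy enol ether, a C4 mixed ketal, C5H2 and allyl-bearing C6. Its neighbouring oxygen-bearing carbons C3 and C4 are the inner carbons of 2,3-dimethoxybuta-1,3-diene, C2 and C5 are the diene CH2 termini, and C1/C6 are the α/β carbons of an (E)-hexa-2,5-dienoyl dienophile.
2. Last disconnection, C4–OAr: 16 goes back to the enediol diether ketone 11 and phenol 14 (I+ onto C3=C4, phenol onto C4, loss of HI across C2–C3).
3. The C1 ketone of 11 is the acyl-bearing carbon of cycloadduct 7 after a one-carbon degradation run only under basic or neutral conditions (ester, α-hydroxy ester, 1,2-diol, glycol cleavage).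
4. Ring order: the cyclohexene is the only ring made (step 4, bonds C1–C2 and C5–C6, C6 set by the catalyst). The arene is bought and ortho-allylated by Claisen rearrangement.
5. Dienophile 5 is built imide first and vinyl last (Stille coupling), so its doubly allylic CH2 never meets base.

Key step: step 4

Remark: the ring numbering C1–C6 of the target is used for all ring intermediates. The configuration at C1 of 9 and 10 is not controlled and does not matter, because step 8 makes C1 trigonal.

## Route

Step 1
Reactants: 1 (E)-4-bromobut-2-enoic acid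
Product: 2 (E)-4-bromobut-2-enoyl chloride
Conditions: (COCl)2, DMF (cat.), CH2Cl2, 0 °C to rt; concentrated and used crude
Reagents that add atoms: oxalyl chloride, ClC(=O)C(=O)Cl
Why: Acid chloride formation through catalytic chloroiminium (Vilsmeier-type) activation is neutral enough to leave the allylic bromide and the E alkene untouched.

Step 2
Reactants: 2 (E)-4-bromobut-2-enoyl chloride; 3 oxazolidin-2-one
Product: 4 3-[(E)-4-bromobut-2-enoyl]oxazolidin-2-one
Conditions: 3, n-BuLi, THF, −78 °C; then 2, −78 to 0 °C
Reagents that add atoms: none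
Why: N-acylation of the lithiated oxazolidinone works because the acyl chloride reacts far faster than the allylic bromide at −78 °C, so substitution and conjugate addition should not compete.

Step 3
Reactants: 4 3-[(E)-4-bromobut-2-enoyl]oxazolidin-2-one
Product: 5 3-[(2E)-hexa-2,5-dienoyl]oxazolidin-2-one
Conditions: Bu3SnCH=CH2, Pd2(dba)3 (2.5 mol%), AsPh3 (10 mol%), THF, rt to 45 °C
Reagents that add atoms: tributyl(vinyl)stannane, C=C[Sn](CCCC)(CCCC)CCCC
Why: In this Stille allyl–vinyl coupling the π-allylpalladium species from the 4-bromocrotonoyl unit couples at its unsubstituted terminus and keeps the E-enoyl bond, and the neutral medium avoids base-induced drift of the skipped diene into the conjugated sorboyl system.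

Step 4
Reactants: 5 3-[(2E)-hexa-2,5-dienoyl]oxazolidin-2-one; 6 2,3-dimethoxybuta-1,3-diene
Product: 7 3-{[(1R,6R)-6-allyl-3,4-dimethoxycyclohex-3-en-1-yl]carbonyl}oxazolidin-2-one
Conditions: [Cu((S,S)-t-Bu-box)](SbF6)2 (10 mol%, preformed from CuCl2, AgSbF6 and 2,2'-isopropylidenebis[(4S)-4-tert-butyl-2-oxazoline]), 6 (3 equiv), 4 Å MS, CH2Cl2, −20 °C to rt; filtration through Et3N-deactivated silica
Reagents that add atoms: none
Why: The imide binds divalent copper through both carbonyl oxygens in a square-planar chelate that lowers the LUMO of the α,β-alkene and locks it s-cis, and the electron-rich diene then adds in a concerted, asynchronous, suprafacial [4+2] cycloaddition in which the bond from a diene CH2 to the β-carbon (C5–C6) runs ahead of C1–C2. The closest known reaction type is the copper bis(oxazoline)-catalysed enantioselective Diels–Alder reaction of N-crotonoyl and N-acryloyl oxazolidinones with cyclopentadiene and acyclic dienes. The single new ring, the six-membered carbocycle, is closed intermolecularly by these two σ bonds, with the diene reacting through its s-cis conformer. The trans relation of C1 and C6 follows from the E geometry of the dienophile, and the absolute configuration follows from the tert-butyl group of the (S,S)-ligand, which covers the Cα-Si face so that the diene arrives on the Cα-Re face and gives (1R,6R). Regio- and endo/exo selectivity do not arise because the diene is symmetrical and unsubstituted at its termini; the step needs π-facial selectivity, secured by chelate and ligand, and chemoselectivity for the conjugated alkene over the terminal vinyl group, secured because only the enoyl bond is Lewis-acid activated. The aprotic, base-free medium, the sieves and the excess diene should keep the doubly allylic CH2 of 5 out of conjugation and the enol ethers from hydrolysis.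

Step 5
Reactants: 7 3-{[(1R,6R)-6-allyl-3,4-dimethoxycyclohex-3-en-1-yl]carbonyl}oxazolidin-2-one
Product: 8 methyl (1R,6R)-6-allyl-3,4-dimethoxycyclohex-3-ene-1-carboxylate
Conditions: NaOMe (20 mol%), MeOH–THF, 0 °C
Reagents that add atoms: methanol, CO
Why: Base-catalysed methanolysis (transesterification) at the exocyclic imide carbonyl avoids a free carboxylic acid next to the acid-labile enediol diether, and any epimerisation at C1 is harmless because that centre is erased later.

Step 6
Reactants: 8 methyl (1R,6R)-6-allyl-3,4-dimethoxycyclohex-3-ene-1-carboxylate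
Product: 9 methyl (6R)-6-allyl-1-hydroxy-3,4-dimethoxycyclohex-3-ene-1-carboxylate (C1 epimers, either serves)
Conditions: KN(SiMe3)2, THF, −78 °C; 2-(phenylsulfonyl)-3-phenyloxaziridine, −78 °C; aq NH4Cl
Reagents that add atoms: 2-(phenylsulfonyl)-3-phenyloxaziridine, O=S(=O)(c1ccccc1)N1OC1c1ccccc1
Why: In this N-sulfonyloxaziridine enolate hydroxylation C1–H is the only acidic C–H, the potassium enolate takes up oxygen far faster than the neutral enediol diether at −78 °C, and C6 is not touched.

Step 7
Reactants: 9 methyl (6R)-6-allyl-1-hydroxy-3,4-dimethoxycyclohex-3-ene-1-carboxylate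
Product: 10 (6R)-6-allyl-1-(hydroxymethyl)-3,4-dimethoxycyclohex-3-en-1-ol
Conditions: LiAlH4, Et2O, 0 °C; H2O, aq NaOH work-up
Reagents that add atoms: none
Why: Hydride reduction of the ester to the primary alcohol leaves enol ethers and isolated alkenes alone, and the work-up stays basic.

Step 8
Reactants: 10 (6R)-6-allyl-1-(hydroxymethyl)-3,4-dimethoxycyclohex-3-en-1-ol
Product: 11 (6R)-6-allyl-3,4-dimethoxycyclohex-3-en-1-one
Conditions: NaIO4, THF–pH 7 phosphate buffer, 0 °C; extracted and used at once
Reagents that add atoms: none
Why: Malaprade glycol cleavage of the tertiary/primary 1,2-diol releases the C1 ketone at neutral pH and low temperature, which should keep C3=C4 out of conjugation and C6, now the only stereocentre, from enolising.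

Step 9
Reactants: 12 3,4-dimethoxyphenol
Product: 13 4-(allyloxy)-1,2-dimethoxybenzene
Conditions: allyl bromide, K2CO3, acetone, reflux
Reagents that add atoms: allyl bromide, C=CCBr
Why: This is a Williamson ether synthesis of a phenoxide with a reactive primary allylic halide.

Step 10
Reactants: 13 4-(allyloxy)-1,2-dimethoxybenzene
Product: 14 2-allyl-4,5-dimethoxyphenol
Conditions: N,N-diethylaniline, 190 °C
Reagents that add atoms: none
Why: The aromatic Claisen rearrangement ([3,3]-sigmatropic shift, then tautomerisation) should go to the open ortho position rather than the one flanked by a methoxy group.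

Step 11
Reactants: 11 (6R)-6-allyl-3,4-dimethoxycyclohex-3-en-1-one; 14 2-allyl-4,5-dimethoxyphenol
Product: 16 (4R,6R)-6-allyl-4-(2-allyl-4,5-dimethoxyphenoxy)-3,4-dimethoxycyclohex-2-en-1-one, via 3-iodo ketal 15 (not isolated)
Conditions: 14 (2 equiv), 4 Å MS, CH2Cl2, −78 °C, dark; NIS (1.05 equiv, added last as a THF solution), −78 to −40 °C; then Et3N, −40 to 0 °C; aq Na2S2O3/NaHCO3
Reagents that add atoms: none
Why: Proposed new method: the tetrasubstituted C3=C4 enediol diether is by far the most nucleophilic π bond present, so I+ from NIS should add there first, with iodine on C3 and the charge as a methoxy-stabilised oxocarbenium ion on C4, the carbon farther from the electron-withdrawing C1 carbonyl; phenol 14 then adds to C4 anti to iodine along the axial trajectory of the half-chair that keeps the C6 allyl group equatorial (trans-diaxial opening), which places the aryloxy group trans to the allyl group and so sets (4R), while the succinimide anion takes up the phenol proton so that no strong acid appears; Et3N then removes the axial, ketone-activated C2–H antiperiplanar to the axial C3–I bond of 15 and gives the conjugated C2=C3 methoxy enone; the closest known reaction types are the NIS-mediated iodoalkoxylation of enol ethers and glycals by alcohols and phenols and the amine-induced dehydrohalogenation of β-halo ketones, neither shown so far on a 1,2-dialkoxyalkene in which the halogen-bearing carbon also carries an alkoxy group.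

## Compound list

1 | (E)-4-bromobut-2-enoic acid | OC(=O)/C=C/CBr | starting material
2 | (E)-4-bromobut-2-enoyl chloride | ClC(=O)/C=C/CBr | intermediate
3 | oxazolidin-2-one | O=C1NCCO1 | starting material
4 | 3-[(E)-4-bromobut-2-enoyl]oxazolidin-2-one | O=C(/C=C/CBr)N1CCOC1=O | intermediate
5 | 3-[(2E)-hexa-2,5-dienoyl]oxazolidin-2-one | C=CC/C=C/C(=O)N1CCOC1=O | intermediate
6 | 2,3-dimethoxybuta-1,3-diene | C=C(OC)C(OC)=C | starting material
7 | 3-{[(1R,6R)-6-allyl-3,4-dimethoxycyclohex-3-en-1-yl]carbonyl}oxazolidin-2-one | C=CC[C@@H]1CC(OC)=C(OC)C[C@H]1C(=O)N1CCOC1=O | intermediate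
8 | methyl (1R,6R)-6-allyl-3,4-dimethoxycyclohex-3-ene-1-carboxylate | C=CC[C@@H]1CC(OC)=C(OC)C[C@H]1C(=O)OC | intermediate
9 | methyl (6R)-6-allyl-1-hydroxy-3,4-dimethoxycyclohex-3-ene-1-carboxylate (C1 open) | C=CC[C@@H]1CC(OC)=C(OC)CC1(O)C(=O)OC | intermediate
10 | (6R)-6-allyl-1-(hydroxymethyl)-3,4-dimethoxycyclohex-3-en-1-ol (C1 open) | C=CC[C@@H]1CC(OC)=C(OC)CC1(O)CO | intermediate
11 | (6R)-6-allyl-3,4-dimethoxycyclohex-3-en-1-one | C=CC[C@@H]1CC(OC)=C(OC)CC1=O | intermediate
12 | 3,4-dimethoxyphenol | COc1ccc(O)cc1OC | starting material
13 | 4-(allyloxy)-1,2-dimethoxybenzene | C=CCOc1ccc(OC)c(OC)c1 | intermediate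
14 | 2-allyl-4,5-dimethoxyphenol | C=CCc1cc(OC)c(OC)cc1O | intermediate
15 | (3R,4R,6R)-6-allyl-4-(2-allyl-4,5-dimethoxyphenoxy)-3-iodo-3,4-dimethoxycyclohexan-1-one (iodine trans to aryloxy) | C=CCc1cc(OC)c(OC)cc1O[C@]1(OC)C[C@@H](CC=C)C(=O)C[C@]1(I)OC | intermediate
16 | (4R,6R)-6-allyl-4-(2-allyl-4,5-dimethoxyphenoxy)-3,4-dimethoxycyclohex-2-en-1-one | C=CCc1cc(OC)c(OC)cc1O[C@]1(OC)C[C@@H](CC=C)C(=O)C=C1OC | target

## Step count and risks

Total step count: 11. Longest linear sequence: 9 (steps 1–8 and 11).

**Step 11.**
- Risks:
  - Proton loss at C5 from the C4 oxocarbenium ion may outrun capture by the phenol and lead on to aromatisation of the ring.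
  - Iodonium may transfer to the allyl group or the free ring position of the phenol.
  - Attack may occur at C3 instead of C4.
  - The facial bias at C4 may be weak.
- Fallback, from 11, by oxygen transfer instead of halonium chemistry:
  - Dimethyldioxirane in acetone–CH2Cl2 at −78 °C should epoxidise only the enediol diether, giving (6R)-6-allyl-3,4-epoxy-3,4-dimethoxycyclohexan-1-one F1.
  - Phenol 14 opens F1 at C4, as phenols open 1,2-anhydrosugars, to give the C3 hemiketal F2.
  - The hemiketal loses methanol to give (4R,6R)-6-allyl-4-(2-allyl-4,5-dimethoxyphenoxy)-4-methoxycyclohexane-1,3-dione F3.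
  - O-methylation of this cyclic 1,3-dione with (trimethylsilyl)diazomethane in toluene–MeOH, with separation from the regioisomeric vinylogous ester, comes back to the route at 16.

**Step 4.**
- Risks:
  - The β-substituted imide may cycloadd slowly.
  - The Lewis acid may oligomerise or hydrolyse the diene.
  - The skipped diene may drift into conjugation on the Lewis acid.
  - Facial selectivity may erode through a background or stepwise pathway.
- Fallback, from 2, keeping the same bond set but moving stereocontrol from the catalyst to a covalent auxiliary: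
  - Lithiated (R)-4-benzyloxazolidin-2-one is acylated to (4R)-4-benzyl-3-[(E)-4-bromobut-2-enoyl]oxazolidin-2-one F4.
  - Stille vinylation as in step 3 gives (4R)-4-benzyl-3-[(2E)-hexa-2,5-dienoyl]oxazolidin-2-one F5.
  - Cycloaddition with 6 promoted by Et2AlCl in CH2Cl2 at −78 °C takes place on the face away from the benzyl group of the chelated s-cis imide and gives the (1R,6R) adduct F6, whose minor diastereomer can be removed by chromatography or crystallisation.
  - Methanolysis as in step 5 comes back to the route at 8.

**Step 8.**
- Risks: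
  - C3=C4 may migrate into conjugation with the new ketone.
  - The enediol diether may hydrolyse in the aqueous medium.
  - Enolisation at C6 would erode enantiopurity.
- Fallback, from 7, replacing steps 5–8 and releasing the ketone in an anhydrous, neutral medium:
  - LiOH/H2O2 in THF–H2O at 0 °C, then liberation with cold NaH2PO4 buffer, gives (1R,6R)-6-allyl-3,4-dimethoxycyclohex-3-ene-1-carboxylic acid F7.
  - The dianion, made with LiN(i-Pr)2 (2.2 equiv) in THF, is oxygenated with dry O2 at −78 °C to (6R)-6-allyl-1-hydroperoxy-3,4-dimethoxycyclohex-3-ene-1-carboxylic acid F8.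
  - N,N-dimethylformamide dimethyl acetal in CH2Cl2 at rt fragments F8 with loss of CO2 (oxidative decarboxylation) and comes back to the route at 11.

## Further compounds

F1 | step 11 | (6R)-6-allyl-3,4-epoxy-3,4-dimethoxycyclohexan-1-one (epoxide face open) | C=CC[C@@H]1CC2(OC)OC2(OC)CC1=O
F2 | step 11 | (4R,6R)-6-allyl-4-(2-allyl-4,5-dimethoxyphenoxy)-3-hydroxy-3,4-dimethoxycyclohexan-1-one (transient C3 hemiketal) | C=CCc1cc(OC)c(OC)cc1O[C@]1(OC)C[C@@H](CC=C)C(=O)CC1(O)OC
F3 | step 11 | (4R,6R)-6-allyl-4-(2-allyl-4,5-dimethoxyphenoxy)-4-methoxycyclohexane-1,3-dione | C=CCc1cc(OC)c(OC)cc1O[C@]1(OC)C[C@@H](CC=C)C(=O)CC1=O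
F4 | step 4 | (4R)-4-benzyl-3-[(E)-4-bromobut-2-enoyl]oxazolidin-2-one | BrC/C=C/C(=O)N1[C@H](Cc2ccccc2)COC1=O
F5 | step 4 | (4R)-4-benzyl-3-[(2E)-hexa-2,5-dienoyl]oxazolidin-2-one | C=CC/C=C/C(=O)N1[C@H](Cc2ccccc2)COC1=O
F6 | step 4 | (4R)-4-benzyl-3-{[(1R,6R)-6-allyl-3,4-dimethoxycyclohex-3-en-1-yl]carbonyl}oxazolidin-2-one | C=CC[C@@H]1CC(OC)=C(OC)C[C@H]1C(=O)N1[C@H](Cc2ccccc2)COC1=O
F7 | step 8 | (1R,6R)-6-allyl-3,4-dimethoxycyclohex-3-ene-1-carboxylic acid | C=CC[C@@H]1CC(OC)=C(OC)C[C@H]1C(=O)O
F8 | step 8 | (6R)-6-allyl-1-hydroperoxy-3,4-dimethoxycyclohex-3-ene-1-carboxylic acid (C1 open) | C=CC[C@@H]1CC(OC)=C(OC)CC1(OO)C(=O)O
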